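**Retrosynthetic overview**
- The only ring, the ten-membered carbocycle, is closed last by an intramolecular Nozaki–Hiyama–Kishi addition of the C5 alkenyl iodide to the C6 aldehyde; this also creates the free C6 carbinol.
- The acyclic iodo-aldehyde comes from a Weinreb amide (amide-selective reduction) after angeloylation of the C8 hydroxyl.
- The C7–C8 bond is made by an auxiliary-controlled syn aldol between a west aldehyde (C8–C10, C1–C5) and an east N-acylthiazolidinethione (C6, C7, C11–C13) that already carries the C12 angelate.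
- West fragment: Z-alkene by α-iodo-ylide Wittig, then alkenyllithium/ethylene oxide; E-alkenyl iodide by Zr-catalysed carboalumination–iodination.
- East fragment: C11 by Evans alkylation with tert-butyl bromoacetate, then reduction, angeloylation, acid release and loading onto the thiazolidinethione.

Assumption: 5-(trimethylsilyl)pent-4-yn-1-ol, (R)-4-benzyl-1,3-oxazolidin-2-one, (R)-4-benzyl-1,3-thiazolidine-2-thione and angelic acid are bought; atom labels C1–C15 are germacrane numbers (ring C1–C10, side chain C11–C13).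

**West fragment**

Step 1
Reactants: 1 5-(trimethylsilyl)pent-4-yn-1-ol
Product: 2 5-(trimethylsilyl)pent-4-ynal
Conditions: TEMPO (10 mol%), PhI(OAc)2 (1.1 equiv), CH2Cl2, rt
Reagents that add atoms: none
Why: TEMPO/PhI(OAc)2 oxidation of a primary alcohol stops at the aldehyde and leaves the silylalkyne untouched.

Step 2
Reactants: 2 5-(trimethylsilyl)pent-4-ynal
Product: 3 (Z)-(6-iodohept-5-en-1-yn-1-yl)trimethylsilane
Conditions: EtPPh3I, n-BuLi, THF, 0 °C; I2, −78 °C; NaN(SiMe3)2, −20 °C; then 2, −78 → −20 °C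
Reagents that add atoms: ethyltriphenylphosphonium iodide (CC[P+](c1ccccc1)(c1ccccc1)c1ccccc1.[I-]); iodine (II)
Why: Wittig olefination with the α-iodoethylidene ylide (Zhao olefination) gives the (Z)-2-iodoalkene kinetically, with iodine cis to the chain, which fixes the later C10=C1 geometry.

Step 3
Reactants: 3 (Z)-(6-iodohept-5-en-1-yn-1-yl)trimethylsilane
Product: 5 (Z)-3-methyl-8-(trimethylsilyl)oct-3-en-7-yn-1-ol, via alkenyllithium 4 (not isolated)
Conditions: t-BuLi (2.1 equiv), Et2O, −78 °C; ethylene oxide (3 equiv), BF3·OEt2 (1.2 equiv), −78 °C; NaHCO3 aq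
Reagents that add atoms: ethylene oxide (C1CO1)
Why: iodine–lithium exchange retains the alkene geometry, and SN2 opening of BF3-activated ethylene oxide at −78 °C outruns carbolithiation of the silylalkyne, giving the Z homoallylic alcohol (C9, C8).

Step 4
Reactants: 5 (Z)-3-methyl-8-(trimethylsilyl)oct-3-en-7-yn-1-ol
Product: 6 (Z)-3-methyloct-3-en-7-yn-1-ol
Conditions: K2CO3 (0.3 equiv), MeOH, rt
Reagents that add atoms: none
Why: methanolysis of the alkynyl C–Si bond (protodesilylation) frees the terminal alkyne without touching the alkene or alcohol.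

Step 5
Reactants: 6 (Z)-3-methyloct-3-en-7-yn-1-ol
Product: 8 (3Z,7E)-8-iodo-3,7-dimethylocta-3,7-dien-1-ol, via alkenylalane 7 (not isolated)
Conditions: Me3Al (3 equiv), Cp2ZrCl2 (0.3 equiv), CH2Cl2, 0 °C → rt; then I2, THF, −30 → 0 °C
Reagents that add atoms: trimethylaluminium (C[Al](C)C); iodine (II)
Why: Negishi Zr-catalysed carboalumination adds Me–Al syn and regioselectively to the terminal alkyne, and iodinolysis with retention gives the (E)-alkenyl iodide (C4 methyl, C5 iodide).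

Step 6
Reactants: 8 (3Z,7E)-8-iodo-3,7-dimethylocta-3,7-dien-1-ol
Product: 9 (3Z,7E)-8-iodo-3,7-dimethylocta-3,7-dienal
Conditions: Dess–Martin periodinane (1.3 equiv), pyridine (3 equiv), CH2Cl2, 0 °C; filtered and used at once
Reagents that add atoms: none
Why: buffered Dess–Martin oxidation gives the β,γ-unsaturated aldehyde under non-basic conditions, so the Z alkene does not move into conjugation.

**East fragment**

Step 7
Reactants: 10 (R)-4-benzyl-1,3-oxazolidin-2-one
Product: 11 (R)-4-benzyl-3-propanoyl-1,3-oxazolidin-2-one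
Conditions: EtCOCl, Et3N, DMAP (cat.), CH2Cl2, 0 °C → rt
Reagents that add atoms: propanoyl chloride (CCC(Cl)=O)
Why: DMAP-catalysed N-acylation of the oxazolidinone with the acid chloride gives the imide.

Step 8
Reactants: 11 (R)-4-benzyl-3-propanoyl-1,3-oxazolidin-2-one
Product: 13 tert-butyl (3S)-4-[(4R)-4-benzyl-2-oxo-1,3-oxazolidin-3-yl]-3-methyl-4-oxobutanoate, via sodium enolate 12 (not isolated)
Conditions: NaN(SiMe3)2, THF, −78 °C; BrCH2CO2t-Bu, −78 → −40 °C
Reagents that add atoms: tert-butyl bromoacetate (BrCC(=O)OC(C)(C)C)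
Why: Evans asymmetric alkylation of the chelated Z enolate on the face opposite the benzyl group sets the future C11 stereocentre as S.

Step 9
Reactants: 13 tert-butyl (3S)-4-[(4R)-4-benzyl-2-oxo-1,3-oxazolidin-3-yl]-3-methyl-4-oxobutanoate
Product: 14 tert-butyl (3S)-4-hydroxy-3-methylbutanoate
Conditions: LiBH4, H2O (1 equiv), Et2O, 0 °C
Reagents that add atoms: none
Why: borohydride reduction cleaves the activated imide carbonyl to the primary alcohol (C12) while the tert-butyl ester is too hindered to react; C11 is untouched.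

Step 10
Reactants: 14 tert-butyl (3S)-4-hydroxy-3-methylbutanoate
Product: 15 tert-butyl (3S)-3-methyl-4-{[(2Z)-2-methylbut-2-enoyl]oxy}butanoate
Conditions: angelic acid, PPh3, DIAD, THF, 0 °C → rt
Reagents that add atoms: angelic acid (C/C=C(/C)C(=O)O)
Why: Mitsunobu esterification uses the angelate only as a nucleophile, so the Z acid is never activated at its carbonyl and cannot isomerise to tiglate.

Step 11
Reactants: 15 tert-butyl (3S)-3-methyl-4-{[(2Z)-2-methylbut-2-enoyl]oxy}butanoate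
Product: 16 (3S)-3-methyl-4-{[(2Z)-2-methylbut-2-enoyl]oxy}butanoic acid
Conditions: CF3CO2H, CH2Cl2, 0 °C → rt
Reagents that add atoms: none
Why: acidolysis of the tert-butyl ester (loss of isobutene) frees the acid and leaves the primary angelate in place.

Step 12
Reactants: 16 (3S)-3-methyl-4-{[(2Z)-2-methylbut-2-enoyl]oxy}butanoic acid; 17 (R)-4-benzyl-1,3-thiazolidine-2-thione
Product: 18 (2S)-4-[(4R)-4-benzyl-2-sulfanylidene-1,3-thiazolidin-3-yl]-2-methyl-4-oxobutyl (2Z)-2-methylbut-2-enoate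
Conditions: DCC, DMAP (cat.), CH2Cl2, 0 °C → rt
Reagents that add atoms: none
Why: carbodiimide coupling N-acylates the thiazolidinethione to give the aldol donor.

**Union and end game**

Step 13
Reactants: 18 (2S)-4-[(4R)-4-benzyl-2-sulfanylidene-1,3-thiazolidin-3-yl]-2-methyl-4-oxobutyl (2Z)-2-methylbut-2-enoate; 9 (3Z,7E)-8-iodo-3,7-dimethylocta-3,7-dienal
Product: 20 (2S,3R,4S,6Z,10E)-3-{[(4R)-4-benzyl-2-sulfanylidene-1,3-thiazolidin-3-yl]carbonyl}-4-hydroxy-11-iodo-2,6,10-trimethylundeca-6,10-dien-1-yl (2Z)-2-methylbut-2-enoate, via titanium enolate 19 (not isolated)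
Conditions: TiCl4 (1.05 equiv), i-Pr2NEt (1.1 equiv), NMP (1.0 equiv), CH2Cl2, 0 °C; then 9 (1.2 equiv), −78 → −40 °C
Reagents that add atoms: none
Why: Crimmins titanium-mediated Evans-syn aldol, in which the Z enolate reacts through a non-chelated chair transition state on the face opposite the benzyl group, sets C7 and C8 syn, and the weakly basic enolate spares the β,γ-unsaturated aldehyde.

Step 14
Reactants: 20 the aldol adduct named in step 13
Product: 21 (2S,3R,4S,6Z,10E)-4-hydroxy-11-iodo-3-[methoxy(methyl)carbamoyl]-2,6,10-trimethylundeca-6,10-dien-1-yl (2Z)-2-methylbut-2-enoate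
Conditions: MeNH(OMe)·HCl (3 equiv), imidazole (5 equiv), CH2Cl2, rt
Reagents that add atoms: N,O-dimethylhydroxylamine hydrochloride (CNOC.Cl)
Why: the twisted N-acylthiazolidinethione is an active acyl donor, so mild transamination gives the Weinreb amide without touching the angelate or epimerising C7.

Step 15
Reactants: 21 the β-hydroxy Weinreb amide named in step 14
Product: 22 (2S,3R,4S,6Z,10E)-11-iodo-3-[methoxy(methyl)carbamoyl]-2,6,10-trimethylundeca-6,10-diene-1,4-diyl bis[(2Z)-2-methylbut-2-enoate]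
Conditions: angelic acid (3 equiv), 2,4,6-Cl3C6H2COCl (3 equiv), Et3N (6 equiv), toluene, rt; then 21, 75 °C, no DMAP
Reagents that add atoms: angelic acid (C/C=C(/C)C(=O)O)
Why: Yamaguchi mixed-anhydride esterification transfers the less hindered angeloyl group to the C8 hydroxyl with retention at C8, and leaving out nucleophilic catalysts limits Z to E isomerisation.

Step 16
Reactants: 22 the bis-angelate Weinreb amide named in step 15
Product: 24 (2S,3R,4S,6Z,10E)-3-formyl-11-iodo-2,6,10-trimethylundeca-6,10-diene-1,4-diyl bis[(2Z)-2-methylbut-2-enoate], via zirconium hemiaminal 23 (not isolated)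
Conditions: Cp2Zr(H)Cl (1.5 equiv), THF, rt, 20 min; short SiO2 plug, used at once
Reagents that add atoms: none
Why: hydrozirconation of the amide carbonyl (Georg reduction) is faster than reaction with esters or trisubstituted alkenes, and the stable hemiaminal gives the aldehyde only on work-up, so there is no over-reduction.

Step 17
Reactants: 24 the iodo-aldehyde named in step 16
Product: 26 (2S)-2-[(1S,2S,3E,7Z,10S)-2-hydroxy-4,8-dimethyl-10-{[(2Z)-2-methylbut-2-enoyl]oxy}cyclodeca-3,7-dien-1-yl]propyl (2Z)-2-methylbut-2-enoate, via alkenylchromium species 25 (not isolated)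
Conditions: CrCl2 (10 equiv), NiCl2 (0.1 equiv), degassed DMSO, 0.003 M, rt, syringe-pump addition over 12 h; then H2O
Reagents that add atoms: none
Why: intramolecular Nozaki–Hiyama–Kishi macrocyclisation tolerates both esters and keeps the E alkene geometry; C6 is set by substrate control, with addition anti to the C8 acyloxy group (1,3-anti) expected to favour 6S, though this is a prediction and not assured.

**Compound list**
1 | 5-(trimethylsilyl)pent-4-yn-1-ol | C[Si](C)(C)C#CCCCO | starting material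
2 | 5-(trimethylsilyl)pent-4-ynal | C[Si](C)(C)C#CCCC=O | intermediate
3 | (Z)-(6-iodohept-5-en-1-yn-1-yl)trimethylsilane | C/C(I)=C/CCC#C[Si](C)(C)C | intermediate
4 | [(2E)-7-(trimethylsilyl)hept-2-en-6-yn-2-yl]lithium (Li cis to the chain, geometry of 3 retained) | [Li]/C(C)=C\CCC#C[Si](C)(C)C | intermediate (not isolated)
5 | (Z)-3-methyl-8-(trimethylsilyl)oct-3-en-7-yn-1-ol | OCC/C(C)=C\CCC#C[Si](C)(C)C | intermediate
6 | (Z)-3-methyloct-3-en-7-yn-1-ol | OCC/C(C)=C\CCC#C | intermediate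
7 | dimethylaluminium (3Z,7E)-8-(dimethylalumanyl)-3,7-dimethylocta-3,7-dien-1-olate | C[Al](C)OCC/C(C)=C\CC/C(C)=C/[Al](C)C | intermediate (not isolated)
8 | (3Z,7E)-8-iodo-3,7-dimethylocta-3,7-dien-1-ol | OCC/C(C)=C\CC/C(C)=C/I | intermediate
9 | (3Z,7E)-8-iodo-3,7-dimethylocta-3,7-dienal | O=CC/C(C)=C\CC/C(C)=C/I | intermediate
10 | (R)-4-benzyl-1,3-oxazolidin-2-one | O=C1N[C@H](Cc2ccccc2)CO1 | starting material
11 | (R)-4-benzyl-3-propanoyl-1,3-oxazolidin-2-one | CCC(=O)N1[C@H](Cc2ccccc2)COC1=O | intermediate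
12 | sodium (1Z)-1-[(4R)-4-benzyl-2-oxo-1,3-oxazolidin-3-yl]prop-1-en-1-olate | C/C=C(\[O-])N1[C@H](Cc2ccccc2)COC1=O.[Na+] | intermediate (not isolated)
13 | tert-butyl (3S)-4-[(4R)-4-benzyl-2-oxo-1,3-oxazolidin-3-yl]-3-methyl-4-oxobutanoate | O=C(N1[C@H](Cc2ccccc2)COC1=O)[C@@H](C)CC(=O)OC(C)(C)C | intermediate
14 | tert-butyl (3S)-4-hydroxy-3-methylbutanoate | OC[C@@H](C)CC(=O)OC(C)(C)C | intermediate
15 | tert-butyl (3S)-3-methyl-4-{[(2Z)-2-methylbut-2-enoyl]oxy}butanoate | C/C=C(/C)C(=O)OC[C@@H](C)CC(=O)OC(C)(C)C | intermediate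
16 | (3S)-3-methyl-4-{[(2Z)-2-methylbut-2-enoyl]oxy}butanoic acid | C/C=C(/C)C(=O)OC[C@@H](C)CC(=O)O | intermediate
17 | (R)-4-benzyl-1,3-thiazolidine-2-thione | S=C1N[C@H](Cc2ccccc2)CS1 | starting material
18 | (2S)-4-[(4R)-4-benzyl-2-sulfanylidene-1,3-thiazolidin-3-yl]-2-methyl-4-oxobutyl (2Z)-2-methylbut-2-enoate | C/C=C(/C)C(=O)OC[C@@H](C)CC(=O)N1[C@H](Cc2ccccc2)CSC1=S | intermediate
19 | trichlorotitanium (Z)-enolate of 18 (O–Ti cis to the C11 branch) | C/C=C(/C)C(=O)OC[C@@H](C)/C=C(\O[Ti](Cl)(Cl)Cl)N1[C@H](Cc2ccccc2)CSC1=S | intermediate (not isolated)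
20 | (2S,3R,4S,6Z,10E)-3-{[(4R)-4-benzyl-2-sulfanylidene-1,3-thiazolidin-3-yl]carbonyl}-4-hydroxy-11-iodo-2,6,10-trimethylundeca-6,10-dien-1-yl (2Z)-2-methylbut-2-enoate | C/C=C(/C)C(=O)OC[C@@H](C)[C@@H](C(=O)N1[C@H](Cc2ccccc2)CSC1=S)[C@@H](O)C/C(C)=C\CC/C(C)=C/I | intermediate
21 | (2S,3R,4S,6Z,10E)-4-hydroxy-11-iodo-3-[methoxy(methyl)carbamoyl]-2,6,10-trimethylundeca-6,10-dien-1-yl (2Z)-2-methylbut-2-enoate | C/C=C(/C)C(=O)OC[C@@H](C)[C@@H](C(=O)N(C)OC)[C@@H](O)C/C(C)=C\CC/C(C)=C/I | intermediate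
22 | (2S,3R,4S,6Z,10E)-11-iodo-3-[methoxy(methyl)carbamoyl]-2,6,10-trimethylundeca-6,10-diene-1,4-diyl bis[(2Z)-2-methylbut-2-enoate] | C/C=C(/C)C(=O)OC[C@@H](C)[C@@H](C(=O)N(C)OC)[C@@H](OC(=O)/C(C)=C\C)C/C(C)=C\CC/C(C)=C/I | intermediate
23 | O-zirconated hemiaminal of 22 (amide carbon as CH(OZrCp2Cl)N(OMe)Me, configuration at that carbon undefined) | C/C=C(/C)C(=O)OC[C@@H](C)[C@@H](C(O[Zr](Cl)(C1C=CC=C1)C1C=CC=C1)N(C)OC)[C@@H](OC(=O)/C(C)=C\C)C/C(C)=C\CC/C(C)=C/I | intermediate (not isolated)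
24 | (2S,3R,4S,6Z,10E)-3-formyl-11-iodo-2,6,10-trimethylundeca-6,10-diene-1,4-diyl bis[(2Z)-2-methylbut-2-enoate] | C/C=C(/C)C(=O)OC[C@@H](C)[C@@H](C=O)[C@@H](OC(=O)/C(C)=C\C)C/C(C)=C\CC/C(C)=C/I | intermediate
25 | alkenylchromium dichloride from 24 (trivalent chromium in place of iodine, E geometry retained) | C/C=C(/C)C(=O)OC[C@@H](C)[C@@H](C=O)[C@@H](OC(=O)/C(C)=C\C)C/C(C)=C\CC/C(C)=C/[Cr](Cl)Cl | intermediate (not isolated)
26 | (2S)-2-[(1S,2S,3E,7Z,10S)-2-hydroxy-4,8-dimethyl-10-{[(2Z)-2-methylbut-2-enoyl]oxy}cyclodeca-3,7-dien-1-yl]propyl (2Z)-2-methylbut-2-enoate | C/C=C(/C)C(=O)OC[C@@H](C)[C@@H]1[C@@H](OC(=O)/C(C)=C\C)C/C(C)=C\CC/C(C)=C/[C@@H]1O | target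

**Totals**
Total step count: 17.
Longest linear sequence: 11 steps (steps 1–6 then 13–17; the branch through steps 7–12 then 13–17 is also 11).

**Three steps most likely to fail**

Step 17 (macrocyclisation; C6 configuration and the β-acyloxy aldehyde). If the ring closes with the wrong or a mixed configuration at C6, set C6 under reagent control instead. The fallback sets out from 24 and returns at 26. The cyclised material, for example the (6R)-epimeric carbinol F1, is oxidised with Dess–Martin periodinane/pyridine to the macrocyclic enone F2. F2 is then reduced with (S)-Me-CBS oxazaborolidine and BH3·SMe2 in THF at −30 °C, taking the alkenyl branch as the large group, to give 26. Which catalyst enantiomer delivers 6S should be confirmed on the first run, because the branched C7 side competes with the alkenyl group in size.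

Step 16 (amide-selective reduction and stability of 24). If Cp2Zr(H)Cl is unselective or 24 eliminates angelate on formation, reach 24 through alcohol oxidation instead. The fallback sets out from 20 and returns at 24. NaBH4 in THF/EtOH at 0 °C removes the thiazolidinethione reductively and gives the 1,3-diol F3. Et3SiCl/imidazole in CH2Cl2 at −78 °C silylates only the primary hydroxyl to give the primary triethylsilyl ether F4. Angeloylation of the C8 hydroxyl under the conditions of step 15 gives the bis-angelate silyl ether F5. HF·pyridine/pyridine in THF at 0 °C, kept acidic so the C8 angelate does not migrate, frees the primary alcohol F6. Dess–Martin periodinane/pyridine oxidises F6 to 24.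

Step 15 (acylating the hindered C8 hydroxyl without angelate-to-tiglate isomerisation). If direct acylation stalls or gives tiglate, build the Z enoate on the oxygen instead. The fallback sets out from 21 and returns at 22. DCC/DMAP coupling with 2-[bis(2,2,2-trifluoroethoxy)phosphoryl]propanoic acid gives the phosphonopropanoate ester F7. Still–Gennari olefination of F7 with KN(SiMe3)2, 18-crown-6 and acetaldehyde in THF at −78 °C forms the (Z)-2-methylbut-2-enoate kinetically and gives 22.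

**Further compounds**
F1 | step 17 | (2S)-2-[(1S,2R,3E,7Z,10S)-2-hydroxy-4,8-dimethyl-10-{[(2Z)-2-methylbut-2-enoyl]oxy}cyclodeca-3,7-dien-1-yl]propyl (2Z)-2-methylbut-2-enoate (C6 epimer of 26) | C/C=C(/C)C(=O)OC[C@@H](C)[C@@H]1[C@@H](OC(=O)/C(C)=C\C)C/C(C)=C\CC/C(C)=C/[C@H]1O
F2 | step 17 | (2S)-2-[(1R,3E,7Z,10S)-4,8-dimethyl-10-{[(2Z)-2-methylbut-2-enoyl]oxy}-2-oxocyclodeca-3,7-dien-1-yl]propyl (2Z)-2-methylbut-2-enoate | C/C=C(/C)C(=O)OC[C@@H](C)[C@@H]1[C@@H](OC(=O)/C(C)=C\C)C/C(C)=C\CC/C(C)=C/C1=O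
F3 | step 16 | (2S,3S,4S,6Z,10E)-4-hydroxy-3-(hydroxymethyl)-11-iodo-2,6,10-trimethylundeca-6,10-dien-1-yl (2Z)-2-methylbut-2-enoate | C/C=C(/C)C(=O)OC[C@@H](C)[C@@H](CO)[C@@H](O)C/C(C)=C\CC/C(C)=C/I
F4 | step 16 | (2S,3S,4S,6Z,10E)-4-hydroxy-11-iodo-2,6,10-trimethyl-3-{[(triethylsilyl)oxy]methyl}undeca-6,10-dien-1-yl (2Z)-2-methylbut-2-enoate | C/C=C(/C)C(=O)OC[C@@H](C)[C@@H](CO[Si](CC)(CC)CC)[C@@H](O)C/C(C)=C\CC/C(C)=C/I
F5 | step 16 | (2S,3S,4S,6Z,10E)-11-iodo-2,6,10-trimethyl-3-{[(triethylsilyl)oxy]methyl}undeca-6,10-diene-1,4-diyl bis[(2Z)-2-methylbut-2-enoate] | C/C=C(/C)C(=O)OC[C@@H](C)[C@@H](CO[Si](CC)(CC)CC)[C@@H](OC(=O)/C(C)=C\C)C/C(C)=C\CC/C(C)=C/I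
F6 | step 16 | (2S,3S,4S,6Z,10E)-3-(hydroxymethyl)-11-iodo-2,6,10-trimethylundeca-6,10-diene-1,4-diyl bis[(2Z)-2-methylbut-2-enoate] | C/C=C(/C)C(=O)OC[C@@H](C)[C@@H](CO)[C@@H](OC(=O)/C(C)=C\C)C/C(C)=C\CC/C(C)=C/I
F7 | step 15 | (2S,3R,4S,6Z,10E)-4-({2-[bis(2,2,2-trifluoroethoxy)phosphoryl]propanoyl}oxy)-11-iodo-3-[methoxy(methyl)carbamoyl]-2,6,10-trimethylundeca-6,10-dien-1-yl (2Z)-2-methylbut-2-enoate (phosphonate α-carbon undefined) | C/C=C(/C)C(=O)OC[C@@H](C)[C@@H](C(=O)N(C)OC)[C@@H](OC(=O)C(C)P(=O)(OCC(F)(F)F)OCC(F)(F)F)C/C(C)=C\CC/C(C)=C/I
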